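**Plan**

- Retrosynthesis: the five O‑benzyl bonds and the saturated bridge lead back to a diarylalkyne. This is cut at the a5–C(sp) bond into a ring A aryl triflate and a ring B arylacetylene. Ring A is labelled a1 (C–OMe), a2 (CH), a3 (C–OH), a4 and a6 (C–CH2Ar), a5 (C–bridge).
- Enabling feature: with a5 written as C–OH, ring A is a 2,4‑dibenzylphloroglucinol. That is an isomer of a 3‑benzyl‑6‑(2‑arylethyl)‑4‑alkoxy‑2‑pyrone (pyrone C2 = a5, C3 = a4, C4 = a3, C5 = a2, C6 = a1, inner side‑chain CH2 = a6), so cutting a5–a6 leads back to that pyrone.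
- The pyrone is cut at C3–CH2Ar and at the side‑chain CH2–CH2Ar bond, back to 4‑hydroxy‑6‑methyl‑2‑pyrone, a benzylic chloride and an aldehyde. Ring B is cut at its diarylmethane bond and at the alkyne.
- Forward: the pyrone is substituted at the methyl group, at C3 and at O4 (steps 1–3) and ring A is closed from it (step 4). The a1 oxygen is methylated and the a5 oxygen triflated (steps 5, 6), the ring B alkyne is built (steps 7–10), the fragments are joined (step 11) and hydrogenation finishes (step 12).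
- Stereochemistry: the target has no stereocentre and no stereogenic double bond, so nothing has to be set.

Key step: step 4

Remark: 4‑(benzyloxy)phenylboronic acid and ethynyltrimethylsilane are taken as commercial. The transient compounds 5, 9 and 18 carry an uncontrolled alkene geometry or sp3 centre that disappears within the same step.

**Route**

Step 1
Reactants: 1 4‑hydroxy‑6‑methyl‑2H‑pyran‑2‑one; 2 4‑(benzyloxy)benzyl chloride
Product: 3 6‑{2‑[4‑(benzyloxy)phenyl]ethyl}‑4‑hydroxy‑2H‑pyran‑2‑one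
Conditions: LiN(i‑Pr)2 (2.2 equiv), THF–HMPA, −78 °C; then 2, −78 → 0 °C; aq. HCl
Reagents that add atoms: none
Why: Two equivalents of amide base should give the O4,C7‑dianion of 1, whose terminal carbanion is the most nucleophilic site and is benzylated by 2 (γ‑alkylation of a 1,3‑dicarbonyl‑type dianion), while the 4‑oxido group shields C3 and the lactone.

Step 2
Reactants: 3 6‑{2‑[4‑(benzyloxy)phenyl]ethyl}‑4‑hydroxy‑2H‑pyran‑2‑one; 4 4‑(benzyloxy)benzaldehyde
Product: 6 3‑[4‑(benzyloxy)benzyl]‑6‑{2‑[4‑(benzyloxy)phenyl]ethyl}‑4‑hydroxy‑2H‑pyran‑2‑one, via Knoevenagel arylidene pyrandione 5 (not isolated)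
Conditions: L‑proline (20 mol%), Hantzsch ester (1.1 equiv), CH2Cl2, rt
Reagents that add atoms: none
Why: Organocatalytic three‑component reductive alkylation: proline‑mediated Knoevenagel condensation at the nucleophilic C3 gives arylidene 5, which is reduced at once by conjugate hydride transfer from the Hantzsch ester, so that addition of a second pyrone to 5 cannot compete.

Step 3
Reactants: 6 3‑[4‑(benzyloxy)benzyl]‑6‑{2‑[4‑(benzyloxy)phenyl]ethyl}‑4‑hydroxy‑2H‑pyran‑2‑one
Product: 7 4‑(benzyloxy)‑3‑[4‑(benzyloxy)benzyl]‑6‑{2‑[4‑(benzyloxy)phenyl]ethyl}‑2H‑pyran‑2‑one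
Conditions: BnOH, PPh3, DIAD, THF, 0 °C → rt
Reagents that add atoms: benzyl alcohol, OCc1ccccc1
Why: Mitsunobu etherification: the 4‑hydroxy‑2‑pyrone is a vinylogous carboxylic acid acidic enough to protonate the betaine, and its oxygen at C4 is benzylated by the benzyloxyphosphonium ion to give the 4‑alkoxy‑2‑pyrone.

Step 4
Reactants: 7 4‑(benzyloxy)‑3‑[4‑(benzyloxy)benzyl]‑6‑{2‑[4‑(benzyloxy)phenyl]ethyl}‑2H‑pyran‑2‑one
Product: 10 5‑(benzyloxy)‑2,4‑bis[4‑(benzyloxy)benzyl]benzene‑1,3‑diol, via ring‑opened benzyl keto ester 8 (not isolated), via cyclohexenedione tautomer 9 (not isolated)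
Conditions: NaOCH2Ph (5 equiv, from NaH and BnOH), dry BnOH, 160 °C, argon; then aq. HCl, 0 °C
Reagents that add atoms: none
Why: Benzyloxide adds to the lactone carbonyl a5 of 7 and the ring opens to the sodium enolate of benzyl ester 8, whose a4=a3 double bond keeps the cis geometry of the pyrone so that the ester stays beside the ketone arm; in hot benzyl alcohol a2 is reprotonated, the a1 ketone can rotate and enolise toward a6, and this enolate attacks the ester, expels benzyloxide and gives 9, which tautomerises to the bis‑phenoxide of 10. The closest known reaction type is the alkoxide‑induced recyclisation of 6‑alkyl‑4‑alkoxy‑2‑pyrones (masked 3,5‑dioxo esters) to phloroglucinol monoethers, an intramolecular Claisen (Dieckmann‑type) condensation that is known to need high temperature. Ring A closes in a 6‑(enolendo)‑exo‑trig mode, which Baldwin's rules for enolates allow. No stereocentre survives, since the a6 centre of 9 is lost on aromatisation. The step needs C‑acylation through a6 alone, and the chain secures this because a2 could only close a four‑membered ring and the ester has no α‑hydrogen, while reclosure through the enolate oxygen merely returns 7 and stays in equilibrium until the irreversible aromatisation drains it. Benzyloxide as the base makes exchange at the a3 ether and at the ester degenerate, and dry conditions prevent saponification and decarboxylation, which would delete a5.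

Step 5
Reactants: 10 5‑(benzyloxy)‑2,4‑bis[4‑(benzyloxy)benzyl]benzene‑1,3‑diol
Product: 11 3‑(benzyloxy)‑2,6‑bis[4‑(benzyloxy)benzyl]‑5‑methoxyphenol
Conditions: MeI (1.05 equiv), K2CO3 (1.1 equiv), acetone, rt
Reagents that add atoms: iodomethane, CI
Why: Williamson ether synthesis under substrate control: the a1 hydroxyl has a single ortho substituent whereas the a5 hydroxyl lies between two arylmethyl groups, so with about one equivalent of MeI the more accessible phenoxide should be alkylated first, and acetone as solvent favours O‑ over C‑methylation.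

Step 6
Reactants: 11 3‑(benzyloxy)‑2,6‑bis[4‑(benzyloxy)benzyl]‑5‑methoxyphenol
Product: 12 3‑(benzyloxy)‑2,6‑bis[4‑(benzyloxy)benzyl]‑5‑methoxyphenyl trifluoromethanesulfonate
Conditions: Tf2O, pyridine, CH2Cl2, 0 °C
Reagents that add atoms: trifluoromethanesulfonic anhydride, O=S(=O)(OS(=O)(=O)C(F)(F)F)C(F)(F)F
Why: Aryl triflate formation at the a5 phenol, the only free hydroxyl left in 11, for which the small and very electrophilic anhydride should overcome the two flanking arylmethyl groups.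

Step 7
Reactants: 13 4‑bromo‑2‑hydroxybenzaldehyde
Product: 14 2‑(benzyloxy)‑4‑bromobenzaldehyde
Conditions: BnBr, K2CO3, DMF, rt
Reagents that add atoms: benzyl bromide, BrCc1ccccc1
Why: Williamson ether synthesis at the phenol, whose hydrogen bond to the aldehyde is broken by carbonate in DMF, while the aldehyde and the aryl bromide are untouched.

Step 8
Reactants: 14 2‑(benzyloxy)‑4‑bromobenzaldehyde; 15 [4‑(benzyloxy)phenyl]boronic acid
Product: 19 2‑(benzyloxy)‑1‑[4‑(benzyloxy)benzyl]‑4‑bromobenzene, via tosylhydrazone 16 (not isolated), via aryldiazomethane 17 (not isolated), via benzylic boronic acid 18 (not isolated)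
Conditions: TsNHNH2, 1,4‑dioxane, 80 °C; then 15, K2CO3, 110 °C
Reagents that add atoms: none
Why: Barluenga reductive coupling: condensation gives tosylhydrazone 16, carbonate‑induced loss of sulfinate gives diazo compound 17, which adds to the boron of 15 and undergoes a 1,2‑aryl shift with loss of N2 to boronic acid 18, and protodeboronation of this doubly benzylic boronic acid leaves the diarylmethane; no transition metal is present, so the C–Br bond is kept.

Step 9
Reactants: 19 2‑(benzyloxy)‑1‑[4‑(benzyloxy)benzyl]‑4‑bromobenzene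
Product: 20 ({3‑(benzyloxy)‑4‑[4‑(benzyloxy)benzyl]phenyl}ethynyl)trimethylsilane
Conditions: ethynyltrimethylsilane, PdCl2(PPh3)2 (3 mol%), CuI (5 mol%), Et3N–THF, 60 °C
Reagents that add atoms: ethynyltrimethylsilane, C#C[Si](C)(C)C
Why: Sonogashira coupling of an unhindered aryl bromide with a silyl‑capped acetylene, the silyl group preventing double arylation.

Step 10
Reactants: 20 ({3‑(benzyloxy)‑4‑[4‑(benzyloxy)benzyl]phenyl}ethynyl)trimethylsilane
Product: 21 2‑(benzyloxy)‑1‑[4‑(benzyloxy)benzyl]‑4‑ethynylbenzene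
Conditions: K2CO3 (cat.), MeOH–THF, rt
Reagents that add atoms: none
Why: Methoxide‑mediated protodesilylation of the alkynylsilane, to which the benzyl ethers are inert.

Step 11
Reactants: 12 3‑(benzyloxy)‑2,6‑bis[4‑(benzyloxy)benzyl]‑5‑methoxyphenyl trifluoromethanesulfonate; 21 2‑(benzyloxy)‑1‑[4‑(benzyloxy)benzyl]‑4‑ethynylbenzene
Product: 22 1‑(benzyloxy)‑2,4‑bis[4‑(benzyloxy)benzyl]‑3‑({3‑(benzyloxy)‑4‑[4‑(benzyloxy)benzyl]phenyl}ethynyl)‑5‑methoxybenzene
Conditions: PdCl2(MeCN)2 (5 mol%), XPhos (15 mol%), Cs2CO3, MeCN–THF, 80 °C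
Reagents that add atoms: none
Why: Copper‑free Sonogashira coupling: zerovalent palladium carrying the bulky biarylphosphine should insert into the doubly ortho‑substituted C–OTf bond and the carbonate‑deprotonated alkyne is then transferred and reductively eliminated, while leaving copper out suppresses oxidative dimerisation of 21 during the slow oxidative addition.

Step 12
Reactants: 22 1‑(benzyloxy)‑2,4‑bis[4‑(benzyloxy)benzyl]‑3‑({3‑(benzyloxy)‑4‑[4‑(benzyloxy)benzyl]phenyl}ethynyl)‑5‑methoxybenzene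
Product: 23 2,4‑bis(4‑hydroxybenzyl)‑3‑{2‑[3‑hydroxy‑4‑(4‑hydroxybenzyl)phenyl]ethyl}‑5‑methoxyphenol (CNP0207338.0)
Conditions: H2 (1 atm), 10% Pd/C, THF–MeOH, rt
Reagents that add atoms: none
Why: Heterogeneous hydrogenation over palladium should saturate the diarylalkyne to the ethylene bridge and hydrogenolyse the five O‑benzyl ethers to toluene, while the aryl methyl ether and the diarylmethane C–C bonds are inert.

**Compound list**

1 | 4‑hydroxy‑6‑methyl‑2H‑pyran‑2‑one | Cc1cc(O)cc(=O)o1 | starting material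
2 | 4‑(benzyloxy)benzyl chloride | ClCc1ccc(OCc2ccccc2)cc1 | starting material
3 | 6‑{2‑[4‑(benzyloxy)phenyl]ethyl}‑4‑hydroxy‑2H‑pyran‑2‑one | O=c1cc(O)cc(CCc2ccc(OCc3ccccc3)cc2)o1 | intermediate
4 | 4‑(benzyloxy)benzaldehyde | O=Cc1ccc(OCc2ccccc2)cc1 | starting material
5 | 3‑[4‑(benzyloxy)benzylidene]‑6‑{2‑[4‑(benzyloxy)phenyl]ethyl}‑2H‑pyran‑2,4(3H)‑dione (alkene geometry not defined) | O=C1OC(CCc2ccc(OCc3ccccc3)cc2)=CC(=O)C1=Cc1ccc(OCc2ccccc2)cc1 | intermediate (not isolated)
6 | 3‑[4‑(benzyloxy)benzyl]‑6‑{2‑[4‑(benzyloxy)phenyl]ethyl}‑4‑hydroxy‑2H‑pyran‑2‑one | O=c1oc(CCc2ccc(OCc3ccccc3)cc2)cc(O)c1Cc1ccc(OCc2ccccc2)cc1 | intermediate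
7 | 4‑(benzyloxy)‑3‑[4‑(benzyloxy)benzyl]‑6‑{2‑[4‑(benzyloxy)phenyl]ethyl}‑2H‑pyran‑2‑one | O=c1oc(CCc2ccc(OCc3ccccc3)cc2)cc(OCc2ccccc2)c1Cc1ccc(OCc2ccccc2)cc1 | intermediate (key‑step precursor)
8 | benzyl (2E)‑3‑(benzyloxy)‑2‑[4‑(benzyloxy)benzyl]‑7‑[4‑(benzyloxy)phenyl]‑5‑oxohept‑2‑enoate (present as its sodium enolate) | O=C(OCc1ccccc1)/C(Cc1ccc(OCc2ccccc2)cc1)=C(/OCc1ccccc1)CC(=O)CCc1ccc(OCc2ccccc2)cc1 | intermediate (not isolated)
9 | 5‑(benzyloxy)‑2,4‑bis[4‑(benzyloxy)benzyl]cyclohex‑4‑ene‑1,3‑dione (racemic at C2) | O=C1CC(OCc2ccccc2)=C(Cc2ccc(OCc3ccccc3)cc2)C(=O)C1Cc1ccc(OCc2ccccc2)cc1 | intermediate (not isolated)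
10 | 5‑(benzyloxy)‑2,4‑bis[4‑(benzyloxy)benzyl]benzene‑1,3‑diol | Oc1cc(OCc2ccccc2)c(Cc2ccc(OCc3ccccc3)cc2)c(O)c1Cc1ccc(OCc2ccccc2)cc1 | intermediate (key‑step product)
11 | 3‑(benzyloxy)‑2,6‑bis[4‑(benzyloxy)benzyl]‑5‑methoxyphenol | COc1cc(OCc2ccccc2)c(Cc2ccc(OCc3ccccc3)cc2)c(O)c1Cc1ccc(OCc2ccccc2)cc1 | intermediate
12 | 3‑(benzyloxy)‑2,6‑bis[4‑(benzyloxy)benzyl]‑5‑methoxyphenyl trifluoromethanesulfonate | COc1cc(OCc2ccccc2)c(Cc2ccc(OCc3ccccc3)cc2)c(OS(=O)(=O)C(F)(F)F)c1Cc1ccc(OCc2ccccc2)cc1 | intermediate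
13 | 4‑bromo‑2‑hydroxybenzaldehyde | O=Cc1ccc(Br)cc1O | starting material
14 | 2‑(benzyloxy)‑4‑bromobenzaldehyde | O=Cc1ccc(Br)cc1OCc1ccccc1 | intermediate
15 | [4‑(benzyloxy)phenyl]boronic acid | OB(O)c1ccc(OCc2ccccc2)cc1 | starting material
16 | N'‑{(E)‑[2‑(benzyloxy)‑4‑bromophenyl]methylidene}‑4‑methylbenzenesulfonohydrazide | Cc1ccc(cc1)S(=O)(=O)N/N=C/c1ccc(Br)cc1OCc1ccccc1 | intermediate (not isolated)
17 | 2‑(benzyloxy)‑4‑bromo‑1‑(diazomethyl)benzene | [N-]=[N+]=Cc1ccc(Br)cc1OCc1ccccc1 | intermediate (not isolated)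
18 | {[2‑(benzyloxy)‑4‑bromophenyl][4‑(benzyloxy)phenyl]methyl}boronic acid (racemic) | OB(O)C(c1ccc(OCc2ccccc2)cc1)c1ccc(Br)cc1OCc1ccccc1 | intermediate (not isolated)
19 | 2‑(benzyloxy)‑1‑[4‑(benzyloxy)benzyl]‑4‑bromobenzene | Brc1ccc(Cc2ccc(OCc3ccccc3)cc2)c(OCc2ccccc2)c1 | intermediate
20 | ({3‑(benzyloxy)‑4‑[4‑(benzyloxy)benzyl]phenyl}ethynyl)trimethylsilane | C[Si](C)(C)C#Cc1ccc(Cc2ccc(OCc3ccccc3)cc2)c(OCc2ccccc2)c1 | intermediate
21 | 2‑(benzyloxy)‑1‑[4‑(benzyloxy)benzyl]‑4‑ethynylbenzene | C#Cc1ccc(Cc2ccc(OCc3ccccc3)cc2)c(OCc2ccccc2)c1 | intermediate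
22 | 1‑(benzyloxy)‑2,4‑bis[4‑(benzyloxy)benzyl]‑3‑({3‑(benzyloxy)‑4‑[4‑(benzyloxy)benzyl]phenyl}ethynyl)‑5‑methoxybenzene | COc1cc(OCc2ccccc2)c(Cc2ccc(OCc3ccccc3)cc2)c(C#Cc2ccc(Cc3ccc(OCc4ccccc4)cc3)c(OCc3ccccc3)c2)c1Cc1ccc(OCc2ccccc2)cc1 | intermediate
23 | 2,4‑bis(4‑hydroxybenzyl)‑3‑{2‑[3‑hydroxy‑4‑(4‑hydroxybenzyl)phenyl]ethyl}‑5‑methoxyphenol | COc1cc(O)c(Cc2ccc(O)cc2)c(CCc2ccc(Cc3ccc(O)cc3)c(O)c2)c1Cc1ccc(O)cc1 | target

**Count**

Total steps: 12. Longest linear sequence: 8 steps (steps 1–6, 11, 12); the ring B branch (steps 7–10) joins at step 11.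

**Steps most likely to fail**

Step 4. The Claisen closure at the secondary a6 carbon may be slower than competing processes at the temperature it needs. These are hydride transfer from benzyloxide to the a1 ketone (Meerwein–Ponndorf–Verley type, which removes the nucleophile), alkoxide attack at the CH2 of the a3 benzyl enol ether (dealkylation to an inert 4‑pyronate), and plain return to the pyrone on quench. The fallback uses the identity of the two arylmethyl groups on ring A, which lets the methyl ether be placed on the pyrone. It sets out from 6, which would be O‑methylated (Me2SO4, K2CO3, acetone, reflux) to 3‑[4‑(benzyloxy)benzyl]‑6‑{2‑[4‑(benzyloxy)phenyl]ethyl}‑4‑methoxy‑2H‑pyran‑2‑one F1. Recyclisation under the classical conditions of this ring transformation (NaOMe, MeOH, sealed vessel, about 185 °C) should give 2,4‑bis[4‑(benzyloxy)benzyl]‑5‑methoxybenzene‑1,3‑diol F2. Benzylation of its less hindered hydroxyl (BnBr, about one equivalent, K2CO3, acetone) then gives 11, where the fallback comes back to the route, so step 5 is no longer needed.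

Step 5. Discrimination between the two phenoxides may be insufficient, leading to methylation at the hindered a5 oxygen, double methylation, or C‑methylation at a2 of the electron‑rich ring. The fallback replaces the small electrophile by a bulky, removable one and moves the methylation to a stage where only one hydroxyl is free. It sets out from 10, which would be silylated at the a1 hydroxyl (TBSCl, imidazole, DMF, 0 °C) to 3‑(benzyloxy)‑2,6‑bis[4‑(benzyloxy)benzyl]‑5‑[(tert‑butyldimethylsilyl)oxy]phenol F3. Triflation (Tf2O, pyridine, CH2Cl2) would give 3‑(benzyloxy)‑2,6‑bis[4‑(benzyloxy)benzyl]‑5‑[(tert‑butyldimethylsilyl)oxy]phenyl trifluoromethanesulfonate F4, and desilylation (TBAF buffered with AcOH, THF, 0 °C) would give 3‑(benzyloxy)‑2,6‑bis[4‑(benzyloxy)benzyl]‑5‑hydroxyphenyl trifluoromethanesulfonate F5. Methylation of F5 (MeI, K2CO3, acetone) returns to the route at 12.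

Step 11. Oxidative addition into the doubly ortho‑substituted C–OTf bond may be slow. During that time the valuable alkyne 21 can be consumed by oligomerisation, and carbonate can cleave the triflate at sulfur back to the phenol. The fallback makes the hindered bond with a cheap alkyne used in large excess and joins the fragments at the unhindered aryl bromide. It sets out from 12, which would be coupled with excess ethynyltrimethylsilane (PdCl2(PPh3)2, CuI, Bu4NI, Et3N–DMF, sealed tube, 80 °C) to ({3‑(benzyloxy)‑2,6‑bis[4‑(benzyloxy)benzyl]‑5‑methoxyphenyl}ethynyl)trimethylsilane F6. Desilylation (K2CO3, MeOH–THF) would give 1‑(benzyloxy)‑2,4‑bis[4‑(benzyloxy)benzyl]‑3‑ethynyl‑5‑methoxybenzene F7. Sonogashira coupling of F7 with aryl bromide 19 (PdCl2(PPh3)2, CuI, Et3N–THF, 60 °C) comes back to the route at 22, and steps 9 and 10 are then not needed.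

**Further compounds**

F1 | step 4 | 3‑[4‑(benzyloxy)benzyl]‑6‑{2‑[4‑(benzyloxy)phenyl]ethyl}‑4‑methoxy‑2H‑pyran‑2‑one | COc1cc(CCc2ccc(OCc3ccccc3)cc2)oc(=O)c1Cc1ccc(OCc2ccccc2)cc1
F2 | step 4 | 2,4‑bis[4‑(benzyloxy)benzyl]‑5‑methoxybenzene‑1,3‑diol | COc1cc(O)c(Cc2ccc(OCc3ccccc3)cc2)c(O)c1Cc1ccc(OCc2ccccc2)cc1
F3 | step 5 | 3‑(benzyloxy)‑2,6‑bis[4‑(benzyloxy)benzyl]‑5‑[(tert‑butyldimethylsilyl)oxy]phenol | CC(C)(C)[Si](C)(C)Oc1cc(OCc2ccccc2)c(Cc2ccc(OCc3ccccc3)cc2)c(O)c1Cc1ccc(OCc2ccccc2)cc1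
F4 | step 5 | 3‑(benzyloxy)‑2,6‑bis[4‑(benzyloxy)benzyl]‑5‑[(tert‑butyldimethylsilyl)oxy]phenyl trifluoromethanesulfonate | CC(C)(C)[Si](C)(C)Oc1cc(OCc2ccccc2)c(Cc2ccc(OCc3ccccc3)cc2)c(OS(=O)(=O)C(F)(F)F)c1Cc1ccc(OCc2ccccc2)cc1
F5 | step 5 | 3‑(benzyloxy)‑2,6‑bis[4‑(benzyloxy)benzyl]‑5‑hydroxyphenyl trifluoromethanesulfonate | Oc1cc(OCc2ccccc2)c(Cc2ccc(OCc3ccccc3)cc2)c(OS(=O)(=O)C(F)(F)F)c1Cc1ccc(OCc2ccccc2)cc1
F6 | step 11 | ({3‑(benzyloxy)‑2,6‑bis[4‑(benzyloxy)benzyl]‑5‑methoxyphenyl}ethynyl)trimethylsilane | COc1cc(OCc2ccccc2)c(Cc2ccc(OCc3ccccc3)cc2)c(C#C[Si](C)(C)C)c1Cc1ccc(OCc2ccccc2)cc1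
F7 | step 11 | 1‑(benzyloxy)‑2,4‑bis[4‑(benzyloxy)benzyl]‑3‑ethynyl‑5‑methoxybenzene | COc1cc(OCc2ccccc2)c(Cc2ccc(OCc3ccccc3)cc2)c(C#C)c1Cc1ccc(OCc2ccccc2)cc1
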